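## Retrosynthetic overview

1. Target 12 ⇒ dihydrobenzofuran 4 + pyrone 9 + one CH2 unit; the C7–CH2–pyrone bridge is made last by a Mannich/methide coupling.
2. 4 ⇒ bromophloroacetophenone 2 + myrcene 3. One enantioselective Pd-catalysed Heck/Tsuji–Trost [3+2] heteroannulation forms C3–C3a and O1–C2, sets C2 as R and brings in the whole C10 side chain with its 1,1-disubstituted alkene. This replaces the usual C-geranylation, asymmetric epoxidation, cyclisation and dehydration sequence.
3. 2 ⇒ phloroacetophenone 1 (monobromination); 9 ⇒ 3-pentanone 5 (as silyl enol ether 6) + malonyl dichloride 7.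
4. Ring order: the benzene ring is bought; the dihydrofuran ring (step 2) and the pyranone ring (step 4) are made in separate branches and joined in step 5. No protecting groups.

Assumption: the sense of induction of the chiral ligand in step 2 is fixed by a calibration run (4-acetyl-2-bromophenol + isoprene gives tremetone, whose R enantiomer is known), and the ligand antipode that gives R is used.
Assumption: ionised forms of phenols or enols and catalyst-bound palladium species are treated as mechanism, not as numbered compounds.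

## Route

Step 1
Reactants: 1 2',4',6'-trihydroxyacetophenone
Product: 2 1-(3-bromo-2,4,6-trihydroxyphenyl)ethan-1-one
Conditions: NBS (1.0 equiv), MeCN, −20 → 0 °C, dark
Reagents that add atoms: N-bromosuccinimide (NBS), O=C1CCC(=O)N1Br
Why: Electrophilic aromatic bromination of the phloroglucinol ring; C3 and C5 are equivalent, so one monobromide forms, and low temperature with 1.0 equiv limits the dibromide.

Step 2
Reactants: 2 1-(3-bromo-2,4,6-trihydroxyphenyl)ethan-1-one; 3 myrcene (7-methyl-3-methylideneocta-1,6-diene)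
Product: 4 1-[(2R)-4,6-dihydroxy-2-(6-methylhepta-1,5-dien-2-yl)-2,3-dihydro-1-benzofuran-5-yl]ethan-1-one
Conditions: 3 (3 equiv), Pd2(dba)3·CHCl3 (2.5 mol %), TY-Phos-type chiral sulfinamide–phosphine (Sadphos class, 10 mol %, antipode giving 2R), PhONa (1.2 equiv), 1,4-dioxane, 70 °C
Reagents that add atoms: none
Why: Proposed new method: this extends the known Pd(0)-catalysed enantioselective Heck/Tsuji–Trost (Larock-type) heteroannulation of simple o-bromophenols with 1,3-dienes such as isoprene to an unprotected bromo-acylphloroglucinol and myrcene; oxidative addition into C–Br and aryl transfer to the unhindered vinyl CH2 of the diene give a 2-substituted π-allyl-Pd, which is closed 5-exo at its internal terminus by the 4-phenoxide (the only OH ionised by 1.2 equiv PhONa, the 2- and 6-OH staying chelated to the acetyl C=O), and the chiral ligand fixes C2 as R in this insertion/anti C–O bond formation while the side chain is left as the 1,1-disubstituted alkene.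

Step 3
Reactants: 5 pentan-3-one
Product: 6 (Z)-3-(trimethylsilyloxy)pent-2-ene (Z major; the E isomer reacts the same way)
Conditions: TMSOTf (1.1 equiv), Et3N (1.3 equiv), CH2Cl2, 0 °C
Reagents that add atoms: trimethylsilyl triflate (TMSOTf), C[Si](C)(C)OS(=O)(=O)C(F)(F)F
Why: Soft enolisation and O-silylation of a symmetrical ketone gives a single regioisomer, and the E/Z ratio does not matter because both isomers lead to the same pyrone.

Step 4
Reactants: 6 (Z)-3-(trimethylsilyloxy)pent-2-ene; 7 malonyl dichloride
Product: 9 6-ethyl-4-hydroxy-5-methyl-2H-pyran-2-one, via ketoacyl chloride 8 (not isolated)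
Conditions: Et2O, −78 °C → rt, 16 h
Reagents that add atoms: none
Why: Effenberger pyrone synthesis: C-acylation of the silyl enol ether by one acyl chloride (loss of TMSCl) is followed by lactonisation of the ketone enol onto the second acyl chloride (loss of HCl) to give the 4-hydroxy-2-pyrone.

Step 5
Reactants: 9 6-ethyl-4-hydroxy-5-methyl-2H-pyran-2-one; 4 1-[(2R)-4,6-dihydroxy-2-(6-methylhepta-1,5-dien-2-yl)-2,3-dihydro-1-benzofuran-5-yl]ethan-1-one
Product: 12 3-{[(2R)-5-acetyl-4,6-dihydroxy-2-(6-methylhepta-1,5-dien-2-yl)-2,3-dihydro-1-benzofuran-7-yl]methyl}-6-ethyl-4-hydroxy-5-methyl-2H-pyran-2-one (target CNP0294086.1), via pyrone Mannich base 10 (not isolated), via pyrone methide 11 (not isolated)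
Conditions: 9, Me2N=CH2+ I− (1.1 equiv), NaOAc (1.1 equiv), MeCN, rt, 1 h; then 4, 70 °C
Reagents that add atoms: Eschenmoser's salt (N,N-dimethylmethyleneiminium iodide), C=[N+](C)C.[I-]
Why: Mannich reaction at C3 of the 4-hydroxy-2-pyrone, thermal loss of Me2NH to the pyrone methide and conjugate (Friedel–Crafts-type) addition of the only free aromatic carbon of 4 (C7) form the methylene bridge, as in the known methylene bridging of arzanol-type phloroglucinyl pyrones; the buffered, non-acidic medium leaves both alkenes and the allylic ether stereocentre untouched.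

## Compound list

1 | 2',4',6'-trihydroxyacetophenone | CC(=O)c1c(O)cc(O)cc1O | starting material
2 | 1-(3-bromo-2,4,6-trihydroxyphenyl)ethan-1-one | CC(=O)c1c(O)cc(O)c(Br)c1O | intermediate
3 | myrcene (7-methyl-3-methylideneocta-1,6-diene) | C=CC(=C)CCC=C(C)C | starting material
4 | 1-[(2R)-4,6-dihydroxy-2-(6-methylhepta-1,5-dien-2-yl)-2,3-dihydro-1-benzofuran-5-yl]ethan-1-one | C=C(CCC=C(C)C)[C@H]1Cc2c(O)c(C(C)=O)c(O)cc2O1 | intermediate
5 | pentan-3-one | CCC(=O)CC | starting material
6 | (Z)-3-(trimethylsilyloxy)pent-2-ene | C/C=C(/CC)O[Si](C)(C)C | intermediate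
7 | malonyl dichloride | O=C(Cl)CC(=O)Cl | starting material
8 | 4-methyl-3,5-dioxoheptanoyl chloride (racemic, enolisable; not isolated) | CCC(=O)C(C)C(=O)CC(=O)Cl | intermediate
9 | 6-ethyl-4-hydroxy-5-methyl-2H-pyran-2-one | CCc1oc(=O)cc(O)c1C | intermediate
10 | 3-[(dimethylamino)methyl]-6-ethyl-4-hydroxy-5-methyl-2H-pyran-2-one (not isolated) | CCc1oc(=O)c(CN(C)C)c(O)c1C | intermediate
11 | 6-ethyl-5-methyl-3-methylidene-2H-pyran-2,4(3H)-dione (not isolated) | CCC1=C(C)C(=O)C(=C)C(=O)O1 | intermediate
12 | 3-{[(2R)-5-acetyl-4,6-dihydroxy-2-(6-methylhepta-1,5-dien-2-yl)-2,3-dihydro-1-benzofuran-7-yl]methyl}-6-ethyl-4-hydroxy-5-methyl-2H-pyran-2-one | C=C(CCC=C(C)C)[C@H]1Cc2c(O)c(C(C)=O)c(O)c(Cc3c(O)c(C)c(CC)oc3=O)c2O1 | target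

## Step count and risks

Total step count: 5. Longest linear sequence: 3 (steps 1, 2, 5 or steps 3, 4, 5).

**Most likely to fail, 1: step 2.** The free triol may close through the chelated 2-OH instead of the 4-OH, may be C-allylated, or may slow the catalyst. The fallback sets out from 1 and comes back to the route at 4. It masks the two chelated hydroxyls so that the aryl bromide has a single ortho OH, the substrate type for which the heteroannulation is known. Selective benzylation of the most acidic 4-OH (BnBr, K2CO3, acetone) gives 1-[4-(benzyloxy)-2,6-dihydroxyphenyl]ethan-1-one F1. Capping of the two chelated hydroxyls (MOMCl, NaH, DMF) gives 1-[4-(benzyloxy)-2,6-bis(methoxymethoxy)phenyl]ethan-1-one F2. Hydrogenolysis (H2, Pd/C, EtOAc) gives 1-[4-hydroxy-2,6-bis(methoxymethoxy)phenyl]ethan-1-one F3. NBS then gives 1-[3-bromo-4-hydroxy-2,6-bis(methoxymethoxy)phenyl]ethan-1-one F4. The same asymmetric heteroannulation with 3 gives 1-[(2R)-4,6-bis(methoxymethoxy)-2-(6-methylhepta-1,5-dien-2-yl)-2,3-dihydro-1-benzofuran-5-yl]ethan-1-one F5. Dilute HCl in MeOH at rt, which cleaves carbonyl-flanked MOM ethers easily, returns 4.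

**Most likely to fail, 2: step 5.** The pyrone methide can be captured by pyrone to give the methylene-bis-pyrone, or the aminomethyl group can scramble and give homodimers. The fallback sets out from 4 and comes back at 12 with the roles reversed. Compound 4 is aminomethylated at C7 (Eschenmoser's salt, CH2Cl2, rt) and isolated as 1-[(2R)-7-[(dimethylamino)methyl]-4,6-dihydroxy-2-(6-methylhepta-1,5-dien-2-yl)-2,3-dihydro-1-benzofuran-5-yl]ethan-1-one F6. Heating F6 with pyrone 9 (dioxane, 80 °C) expels Me2NH to give the arene-derived o-quinone methide, which C3 of 9 traps to give 12.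

**Most likely to fail, 3: step 4.** Malonyl dichloride can give double acylation or poor mass balance with a trisubstituted silyl enol ether. The fallback sets out from 6 and comes back at 9 by a stepwise ester route. Lewis-acid-mediated C-acylation of 6 with methyl malonyl chloride (TiCl4, CH2Cl2, −78 °C) gives methyl 4-methyl-3,5-dioxoheptanoate F7. DBU in refluxing toluene then lactonises F7 with loss of methanol to 9.

## Further compounds

F1 | step 2 | 1-[4-(benzyloxy)-2,6-dihydroxyphenyl]ethan-1-one | CC(=O)c1c(O)cc(OCc2ccccc2)cc1O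
F2 | step 2 | 1-[4-(benzyloxy)-2,6-bis(methoxymethoxy)phenyl]ethan-1-one | CC(=O)c1c(OCOC)cc(OCc2ccccc2)cc1OCOC
F3 | step 2 | 1-[4-hydroxy-2,6-bis(methoxymethoxy)phenyl]ethan-1-one | CC(=O)c1c(OCOC)cc(O)cc1OCOC
F4 | step 2 | 1-[3-bromo-4-hydroxy-2,6-bis(methoxymethoxy)phenyl]ethan-1-one | CC(=O)c1c(OCOC)cc(O)c(Br)c1OCOC
F5 | step 2 | 1-[(2R)-4,6-bis(methoxymethoxy)-2-(6-methylhepta-1,5-dien-2-yl)-2,3-dihydro-1-benzofuran-5-yl]ethan-1-one | C=C(CCC=C(C)C)[C@H]1Cc2c(OCOC)c(C(C)=O)c(OCOC)cc2O1
F6 | step 5 | 1-[(2R)-7-[(dimethylamino)methyl]-4,6-dihydroxy-2-(6-methylhepta-1,5-dien-2-yl)-2,3-dihydro-1-benzofuran-5-yl]ethan-1-one | C=C(CCC=C(C)C)[C@H]1Cc2c(O)c(C(C)=O)c(O)c(CN(C)C)c2O1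
F7 | step 4 | methyl 4-methyl-3,5-dioxoheptanoate (racemic, enolisable) | CCC(=O)C(C)C(=O)CC(=O)OC
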